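A small charge of initiator, 2.8 mol% of the free monomer, goes into each flask here, and the violet run reads the same at its last two points.

| setting | red | blue | violet | oak | alder | ash |
|---|---|---|---|---|---|---|
| free monomer | 3 M | 3 M | 3 M | 3.0 M | 3.0 M | 3.0 M |
| transfer agent | 0.080 M | 0.18 M | 0.44 M | 0.100 M | 0.200 M | 0.400 M |
| initiator | 2.8 mol% | 2.8 mol% | 2.8 mol% | 2.8 mol% | 2.8 mol% | 2.8 mol% |
| remark | run made earlier | run made earlier | run made earlier |  |  |  |
| time |  |  |  | 8.0 min | 8.0 min | 8.0 min |

| run | time / min | monomer in chains / % | free monomer / % |
|---|---|---|---|
| red | 0.833 | 16 | 87 |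
| red | 1.50 | 23 | 77 |
| red | 2.50 | 32 | 65 |
| red | 3.00 | 40 | 65 |
| red | 4.00 | 46 | 52 |
| blue | 0.333 | 8 | 95 |
| blue | 0.667 | 11 | 90 |
| blue | 1.00 | 14 | 85 |
| blue | 2.00 | 26 | 73 |
| blue | 4.00 | 37 | 60 |
| violet | 0.333 | 1 | 95 |
| violet | 1.00 | 12 | 86 |
| violet | 2.00 | 23 | 78 |
| violet | 3.00 | 25 | 75 |
| violet | 4.00 | 25 | 75 |

(standard deviation of a reading: 2 percentage points)

- the earlier runs were read with a standard deviation of 2 percentage points
- "hardly changes" means that all values lie within two and a half points (for a concentration: within two and a half percent of the largest)

- amount of monomer in chains at the end, in percent of the free monomer charged for oak, alder, ash, in this order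
- the course of these numbers from the first flask to the last (falls all the way / hardly changes / rises all the way / falls, then rises / rises, then falls)

The early loss of free monomer looks pseudo-first-order. In the red run the logarithm of charged over left climbs at s = 0.172 min⁻¹, and in the violet run at 0.151 min⁻¹ up to 1.00 min, so these readings show little effect of transfer agent at the start. The late readings differ: violet reads 25% in chains at both 3.00 min and 4.00 min, with 75% free.

We call R, the reach, the charge c of transfer agent times the logarithm of charged over left at the stop, read on the violet run as 0.127 M, and we assume it holds across flasks, so the stopping logarithm is R/c.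

From above, we take two estimates as ceilings. Slope s held for 8.0 min gives 74.8% for oak. A reach read two standard deviations high, 0.151 M, gives 52.9% for alder and 31.4% for ash.

From below, we let the logarithm approach R/c exponentially with starting slope s. On red at 4.00 min this curve gives 42.8%, under the 46% read, so we treat it as a floor. It gives 56.8% for oak, 42.9% for alder and 26.8% for ash.

The forecast, holding that “The difference is how long the reaction keeps going”, says 61%, 46%, 27%, falls all the way, which lies inside our brackets, with ash at the lower edge.

The flask gives 64.1%, 48.0%, 29.2%, falls all the way.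

    2 initiator ⇌ resting dimer (K = 11.0 L mol⁻¹, k = 0.120 L mol⁻¹ s⁻¹)
    free monomer + living end → monomer in chains + living end, rate k2*[living end]*[free monomer] (k = 0.0444 L mol⁻¹ s⁻¹)
    free monomer + initiator → living end + monomer in chains (k = 0.0184 L mol⁻¹ s⁻¹)
    living end + transfer agent → dead chain (kL = 0.0327 L mol⁻¹ s⁻¹)

In ash at 80.0 min, dead chain stands at 0.0840 M, against an initiator charge of 0.0840 M. The reach reckons 72.9% free monomer for ash at the stop, and ash holds 70.5% at 80.0 min. For alder the reach reckons 53.1%, and alder holds 46.3% at 80.0 min.

(The earlier runs and the new flask come from a simulation for an exercise; noise was put on by code.)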